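The data stem from a simulated flask for an exercise; the scatter is artificial.

The constants of this flask are not told, only its charges and its readings of target:

| flask | starting material | reagent | catalyst | time |
|---|---|---|---|---|
| alpha | 0.400 M | 1.20 M | 0.00400 M |  |
| gamma | 0.160 M | 0.960 M | 0.00400 M |  |
| epsilon | 0.200 M | 1.20 M | 0.00400 M |  |
| eta | 0.400 M | 1.20 M | 8.00 × 10⁻⁴ M | 12 min |

- alpha run (time / min: [target] / M): 0.53: 0.0230; 1.6: 0.0605; 3.1: 0.1112; 4.9: 0.1578; 7.0: 0.1972; 9.4: 0.2290; 12: 0.2491
- gamma run (time / min: [target] / M): 0.53: 0.0179; 1.6: 0.0502; 3.1: 0.0861; 4.9: 0.1146; 7.0: 0.1234; 9.4: 0.1200; 12: 0.1098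
- epsilon run (time / min: [target] / M): 0.53: 0.0203; 1.6: 0.0562; 3.1: 0.0991; 4.9: 0.1311; 7.0: 0.1489; 9.4: 0.1430; 12: 0.1265

(standard deviation of a reading: 0.001 M)

- Overall: starting material + reagent -> target, with catalyst as catalyst.
- Constant volume, constant temperature.
- Readings of a species count what is bound in complexes too.
- An order is taken over about fifteen percent of the charge, up and down.

* how the opening rate goes with [reagent] round the charge of the alpha run: the exponent of the rate at two percent of starting material gone to target
* how the opening rate goes with [starting material] round the charge of the alpha run: the exponent of the rate at two percent of starting material gone to target (one fixed amount of target, the same in the runs compared)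
* target in the eta run at 12 min, as a share of the starting material charged

So I read the one constant I need from the last two epsilon readings: the fraction of the target present that disappears per minute, which I call the loss constant, 0.0472 min⁻¹. If some making still goes on there, the true loss is larger.

Now the epsilon run in slow motion. In the first instants the first reading gives 0.0383 M min⁻¹ of making, against a loss of 9.57 × 10⁻⁴ M min⁻¹, so target is made much faster than it is lost. The highest epsilon reading is 0.1489 M at 7.0 min, a reading with a scatter of 0.001 M, so near that time making has fallen to about the loss, roughly 0.00703 M min⁻¹. Then the readings fall. The gamma tail gives a smaller figure, 0.0342 min⁻¹, at the same catalyst with 0.960 M of reagent charged against 1.20 M, and with 0.160 M of starting material against 0.200 M. So I suspect the reagent takes part, and I assume the loss keeps its pace in the eta run.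

The eta run has 0.200 of the alpha catalyst. I scale making by that and hold it steady, since the first-reading rate of the epsilon run is 0.0383 M min⁻¹ against 0.0434 M min⁻¹ in the alpha run, with 0.200 M of starting material against 0.400 M. Target made evenly waits on average half of the time, which gives the correction:

alpha making, its own loss put back: 0.0385 M min⁻¹

eta target without loss: 0.0924 M

share kept: 0.717

eta target, of the charge: 16.6%

The forecast gives 0.35 (0.15 to 0.6) for the reagent exponent, 0.13 (0.04 to 0.24) for the starting-material exponent, and 21% (14% to 26%) for the eta share. It reckons “12 min at one-fifth catalyst equals alpha at 2.4 min”. My share is lower than its figure.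

The simulation gives 0.47, 0.032 and 16.7%.

    catalyst + starting material ⇌ catalyst-substrate complex, settled at all times (43.10 M⁻¹)
    catalyst-substrate complex + reagent ⇌ ternary complex, settled at all times (0.9830 M⁻¹)
    ternary complex → target + catalyst (19.62 min⁻¹)
    target + reagent → side product (0.05394 M⁻¹ min⁻¹)
    catalyst + target ⇌ catalyst-product complex, settled at all times (20.30 M⁻¹)

The step target + reagent → side product holds no catalyst, so in the eta run it goes on at its own pace while making runs at 0.200 of the alpha catalyst. That step is what pulls the eta share down: with it the eta run ends at 16.7%, without it at 23.5%, a gap of 6.9 percentage points. Applied to that 23.5% over the mean wait, the loss constant takes 6.7 points.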